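## Structural features

The target is a 20-membered macrolactone (chain numbering C1 = lactone carbonyl to C19 = ring carbinol carbon) with a 2,4-dihydroxypentyl side chain (C20–C24) on C19. In the ring, C1–C3 form a (Z)-enoate, C4 is a secondary carbinol (R) and C5/C6 a trans-epoxide (5S,6S). The C4 hydroxyl and the C5–O bond are threo (syn in the zigzag), which is the relationship that tartrate-controlled epoxidation of a secondary allylic alcohol does not give. Twelve methylene groups (C7–C18) separate this triad from C19 (S), so nothing can be relayed between the two halves. O19, O21 and O23 are all syn (19S,21R,23R); O19 must end acylated while O21 and O23 stay free. The fragile elements are the 4-hydroxy-(2Z)-enoate (attack of O4 on C1 gives a butenolide and opens the macrocycle; nucleophilic catalysts isomerise Z to E), the epoxide next to a free hydroxyl (Payne rearrangement under base, solvolysis under acid) and any 2,3-epoxy aldehyde on the way. The real difficulty is to close the large ring through a Z-enoate that tolerates neither carboxyl activation nor base, and to set C4 threo to the epoxide. The key step exploits the fact that C4 is both a ring atom and a carbinol next to C3: with C1–C3 present as a linear propiolate already esterified to O19, the C3–C4 bond is made by addition of the acetylide to a C4 formyl group on the epoxide. This closes the ring and creates C4 in one event, and the linear C1–C2≡C3 unit keeps O4 away from C1.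

## Logic of the disconnections

25 ⇒ 24. No skeletal bond is cut; the two C–H bonds at C2 and C3 are removed to give the alkyne. The Z geometry then comes from syn delivery of hydrogen, and the labile 4-hydroxy-(2Z)-enoate exists only after the last, neutral step. The gain is that every earlier intermediate carries a linear C1–C3 unit that cannot translactonise. The forward step must stop at the alkene and spare the epoxide.

24 ⇒ 23. The two C–O bonds of an isopropylidene acetal on O21/O23 are restored. The two hydroxyls must be masked as one unit while O19 is acylated and while zinc reagents are used. One protecting group matches the syn-1,3-diol. The forward step needs mild acid that leaves the epoxide alone.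

23 ⇒ 21 (key). The C3–C4 bond is cut, which opens the 20-membered ring and erases the C4 stereocentre. In one sentence: the ring is closed by an intramolecular, ligand-controlled zinc acetylide addition within 21. C4 is the only ring atom that can be made by polar carbonyl addition without activating the carboxyl group, and the nucleophile is already tethered through the ester. The precursor is an acyclic ester-aldehyde that needs no protecting group on O4 and no seco acid. The forward step must add to the Re face of the formyl group, at high dilution, in the presence of epoxide, ester and acetonide.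

21 ⇒ 19 + 20. The O19–C1 ester bond is cut. This is a plain acylation of the one free hydroxyl, and C1–C3 come from a three-carbon commodity acid. The forward step must tolerate the epoxy aldehyde.

19 ⇒ 18 ⇒ 17. No C–C bond is cut: the formyl group goes back to the primary alcohol and O19 to its silyl ether. 17 is the direct product of the asymmetric epoxidation, and the silyl ether on O19 is what the linchpin coupling delivers. The forward oxidation must select the primary alcohol beside a free secondary one.

17 ⇒ 16 ⇒ 15 ⇒ 13 + 14. The two epoxide C–O bonds are cut, then the C5=C6 bond. The (E)-allylic alcohol is the substrate for tartrate-controlled epoxidation, which sets C5 and C6 together, and the E-alkene comes from cross-metathesis of a terminal alkene. The gain is a terminal alkene as the only function at that end. The forward steps need E-selective metathesis and reagent-controlled epoxidation.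

13 ⇒ 12 ⇒ 10 ⇒ 9. The acetonide C–O bonds are cut, then the C21–H bond (back to the ketone), then the carbonyl is returned to a dithiane. C21 is relayed from C23 by a chelation-controlled 1,3-syn reduction, so it needs no reagent control, and its carbon becomes a masked acyl anion. The forward unmasking must spare the terminal alkene.

9 ⇒ 3 + 4 + 5. The C20–C21 and C21–C22 bonds are cut. C21 is flanked by two CH2–CH(O) units, the retron of a double epoxide opening by a dithiane linchpin; the silyl migration that links the two openings differentiates O19 from O23. Three components of similar simplicity result, two of them with a single stereocentre. The forward step needs ordered addition so that O19 receives the silyl group.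

3 ⇒ 2 ⇒ 1. The C19–O and C20–O bonds are cut. One alkene of a symmetric diene becomes the C19 stereocentre through kinetic resolution; the other is kept for the metathesis. The forward steps need statistical mono-epoxidation and resolution.

## Other disconnections considered

Alternative 1: Macrolactonisation at O19–C1, the first idea. The cut gives the (2Z)-4-silyloxy seco acid A1, which a Yamaguchi or Shiina lactonisation would close to the O4-silylated macrolide A2, followed by deprotection to 25. Activating a (Z)-4-oxygenated enoic acid as a mixed anhydride with DMAP present invites conjugate addition–elimination and therefore Z to E isomerisation. O4 must also carry a protecting group orthogonal to that on O19, or the activated acid closes to the butenolide. C4 has to be made in a separate intermolecular step and an ester must be hydrolysed beside the epoxide. The chosen plan makes C4 and the ring together and is two to three steps shorter.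

Alternative 2: Carbonylative macrolactonisation, cutting C1–C2 and C1–O19 with carbon monoxide as C1. The (Z)-iodoalkene alcohol A3 would be closed with zerovalent palladium (Pd(PPh3)4) under CO to the O4-silylated macrolide A4. The acyl-palladium intermediate would be captured by O4 to give a butenolide unless O4 is protected orthogonally to O19. Making the Z-iodoalkene from a propargylic alcohol costs three extra steps (desilylation, iodination, diimide reduction). The key step is of a known type, but the route is longer than the chosen one.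

Alternative 3: Ring-closing metathesis at C5=C6 followed by hydroxyl-directed epoxidation. The diene ester A5 would give the macrocyclic (E)-allylic alcohol A6, which would be epoxidised to 23. The substrate does not secure E/Z control in a 20-membered ring, and the ynoate is a competing site for the ruthenium carbene. Directed epoxidation of an E-disubstituted secondary allylic alcohol favours the erythro product with titanium or vanadium peroxides and has weak facial bias with peracids, whereas the target is threo. The stereotriad would then rest on macrocyclic conformational control that cannot be argued in advance.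

Key step: step 13

Assumption 1: hexadeca-1,15-diene (1) is taken as a commercial diene.
Assumption 2: (R,R)-ProPhenol is written in step 13 on the assumption that it is the ligand hand that delivers a zinc acetylide to the Re face of an aldehyde; if the sense is opposite, (S,S)-ProPhenol is used with no other change.

## Steps

Step 1
Reactants: 1 hexadeca-1,15-diene
Product: 2 rac-2-(tetradec-13-en-1-yl)oxirane
Conditions: mCPBA (0.35 equiv), 1 in excess (recovered), CH2Cl2, 0 °C
Reagents that add atoms: mCPBA (3-chloroperoxybenzoic acid), OOC(=O)c1cccc(Cl)c1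
Why: Prilezhaev epoxidation; with the symmetric diene in excess the mono-epoxide should dominate and is separable from diene and bis-epoxide. No stereocontrol is needed because step 2 resolves C19.

Step 2
Reactants: 2 rac-2-(tetradec-13-en-1-yl)oxirane
Product: 3 (S)-2-(tetradec-13-en-1-yl)oxirane
Conditions: (S,S)-(salen)Co(OAc) (0.5 mol%), H2O (0.55 equiv), THF, 0 °C to rt
Reagents that add atoms: none
Why: Jacobsen hydrolytic kinetic resolution; the (S,S)-catalyst should hydrate the (R)-epoxide selectively and leave (S)-3, which fixes C19. The diol is removed by chromatography.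

Step 3
Reactants: 3 (S)-2-(tetradec-13-en-1-yl)oxirane; 4 2-(tert-butyldimethylsilyl)-1,3-dithiane; 5 (R)-2-methyloxirane
Product: 9 (2R)-1-{2-[(2S)-2-(tert-butyldimethylsilyloxy)hexadec-15-en-1-yl]-1,3-dithian-2-yl}propan-2-ol, via 2-lithio-2-(tert-butyldimethylsilyl)-1,3-dithiane 6 (not isolated), via lithium (2S)-1-[2-(tert-butyldimethylsilyl)-1,3-dithian-2-yl]hexadec-15-en-2-olate 7 (not isolated), via 2-lithio-2-[(2S)-2-(tert-butyldimethylsilyloxy)hexadec-15-en-1-yl]-1,3-dithiane 8 (not isolated)
Conditions: 4, t-BuLi, Et2O, −78 to −45 °C; 3, −78 to −25 °C; then 5, HMPA, THF, −78 °C to rt; H2O quench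
Reagents that add atoms: none
Why: Anion relay chemistry (Corey–Seebach alkylation, HMPA-triggered 1,4-Brook rearrangement, second alkylation) joins three components in one flask. Both epoxides open at CH2, so C19 and C23 are carried over unchanged. The silyl shift leaves O19 silylated and O23 free, which differentiates the two oxygens.

Step 4
Reactants: 9 (2R)-1-{2-[(2S)-2-(tert-butyldimethylsilyloxy)hexadec-15-en-1-yl]-1,3-dithian-2-yl}propan-2-ol
Product: 10 (2R,6S)-6-(tert-butyldimethylsilyloxy)-2-hydroxyicos-19-en-4-one
Conditions: MeI, CaCO3, MeCN–H2O (9:1), 45 °C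
Reagents that add atoms: water, O
Why: S-alkylative dithiane hydrolysis; the buffered, non-oxidising conditions should spare the terminal alkene and the silyl ether and avoid β-elimination of the aldol-type product.

Step 5
Reactants: 10 (2R,6S)-6-(tert-butyldimethylsilyloxy)-2-hydroxyicos-19-en-4-one
Product: 12 (2R,4R,6S)-6-(tert-butyldimethylsilyloxy)icos-19-ene-2,4-diol, via (2R,6S)-6-(tert-butyldimethylsilyloxy)-2-(diethylboryloxy)icos-19-en-4-one 11 (not isolated)
Conditions: Et2BOMe, THF–MeOH (4:1), −78 °C; NaBH4; then MeOH co-evaporation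
Reagents that add atoms: none
Why: Narasaka–Prasad reduction; the boron chelate between O23 and the ketone adopts a half-chair and external hydride adds axially, giving the 1,3-syn diol. C21 (R) is thereby relayed from C23.

Step 6
Reactants: 12 (2R,4R,6S)-6-(tert-butyldimethylsilyloxy)icos-19-ene-2,4-diol
Product: 13 tert-butyldimethyl{[(2S)-1-[(4R,6R)-2,2,6-trimethyl-1,3-dioxan-4-yl]hexadec-15-en-2-yl]oxy}silane
Conditions: 2,2-dimethoxypropane, PPTS (cat.), CH2Cl2, rt
Reagents that add atoms: 2,2-dimethoxypropane, COC(C)(C)OC
Why: Acid-catalysed transacetalisation; the syn-1,3-diol gives a chair dioxane with both substituents equatorial, and the secondary silyl ether should survive PPTS.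

Step 7
Reactants: 13 tert-butyldimethyl{[(2S)-1-[(4R,6R)-2,2,6-trimethyl-1,3-dioxan-4-yl]hexadec-15-en-2-yl]oxy}silane; 14 (E)-but-2-enal
Product: 15 (2E,16S)-16-(tert-butyldimethylsilyloxy)-17-[(4R,6R)-2,2,6-trimethyl-1,3-dioxan-4-yl]heptadec-2-enal
Conditions: 14 (5 equiv), second-generation Hoveyda–Grubbs catalyst RuCl2(H2IMes)(=CH-C6H4-2-OiPr) (5 mol%), CH2Cl2, 40 °C
Reagents that add atoms: none
Why: Olefin cross-metathesis of a terminal alkene with an electron-poor enal partner, which should give the conjugated E-enal selectively with loss of propene.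

Step 8
Reactants: 15 (2E,16S)-16-(tert-butyldimethylsilyloxy)-17-[(4R,6R)-2,2,6-trimethyl-1,3-dioxan-4-yl]heptadec-2-enal
Product: 16 (2E,16S)-16-(tert-butyldimethylsilyloxy)-17-[(4R,6R)-2,2,6-trimethyl-1,3-dioxan-4-yl]heptadec-2-en-1-ol
Conditions: NaBH4, CeCl3·7H2O, MeOH, −20 °C
Reagents that add atoms: none
Why: Luche reduction; 1,2-hydride addition to the enal should give the (E)-allylic alcohol without touching the acetonide or silyl ether.

Step 9
Reactants: 16 (2E,16S)-16-(tert-butyldimethylsilyloxy)-17-[(4R,6R)-2,2,6-trimethyl-1,3-dioxan-4-yl]heptadec-2-en-1-ol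
Product: 17 [(2S,3S)-3-{(13S)-13-(tert-butyldimethylsilyloxy)-14-[(4R,6R)-2,2,6-trimethyl-1,3-dioxan-4-yl]tetradecyl}oxiran-2-yl]methanol
Conditions: Ti(OiPr)4 (20 mol%), L-(+)-diethyl tartrate (24 mol%), t-BuOOH, 4 Å MS, CH2Cl2, −20 °C
Reagents that add atoms: tert-butyl hydroperoxide, CC(C)(C)OO
Why: Sharpless asymmetric epoxidation; L-(+)-tartrate delivers oxygen to the alkene face that gives the (2S,3S)-epoxy alcohol from an (E)-2-alken-1-ol, which sets C5 and C6 together under reagent control. The remote centres are too far away to interfere.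

Step 10
Reactants: 17 [(2S,3S)-3-{(13S)-13-(tert-butyldimethylsilyloxy)-14-[(4R,6R)-2,2,6-trimethyl-1,3-dioxan-4-yl]tetradecyl}oxiran-2-yl]methanol
Product: 18 (2S)-14-[(2S,3S)-3-(hydroxymethyl)oxiran-2-yl]-1-[(4S,6R)-2,2,6-trimethyl-1,3-dioxan-4-yl]tetradecan-2-ol
Conditions: TBAF, AcOH (1:1), THF, rt
Reagents that add atoms: none
Why: Fluoride desilylation; buffering with acetic acid should suppress Payne rearrangement of the epoxy alcohol, and the acetonide is inert to fluoride.

Step 11
Reactants: 18 (2S)-14-[(2S,3S)-3-(hydroxymethyl)oxiran-2-yl]-1-[(4S,6R)-2,2,6-trimethyl-1,3-dioxan-4-yl]tetradecan-2-ol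
Product: 19 (2R,3S)-3-{(13S)-13-hydroxy-14-[(4S,6R)-2,2,6-trimethyl-1,3-dioxan-4-yl]tetradecyl}oxirane-2-carbaldehyde
Conditions: TEMPO (10 mol%), PhI(OAc)2, CH2Cl2, rt
Reagents that add atoms: none
Why: Oxoammonium-mediated oxidation, which is selective for primary over secondary alcohols and stops at the aldehyde. The epoxide α-hydrogen does not enolise, so C5 should be configurationally safe.

Step 12
Reactants: 19 (2R,3S)-3-{(13S)-13-hydroxy-14-[(4S,6R)-2,2,6-trimethyl-1,3-dioxan-4-yl]tetradecyl}oxirane-2-carbaldehyde; 20 prop-2-ynoic acid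
Product: 21 (2S)-14-[(2S,3R)-3-formyloxiran-2-yl]-1-[(4R,6R)-2,2,6-trimethyl-1,3-dioxan-4-yl]tetradecan-2-yl prop-2-ynoate
Conditions: 20, DCC, DMAP (5 mol%), CH2Cl2, −20 °C
Reagents that add atoms: none
Why: Steglich esterification of the only free hydroxyl (O19); the aldehyde is not a partner for the O-acylisourea. Low temperature and little DMAP should limit amine addition to the propiolate.

Step 13
Reactants: 21 (2S)-14-[(2S,3R)-3-formyloxiran-2-yl]-1-[(4R,6R)-2,2,6-trimethyl-1,3-dioxan-4-yl]tetradecan-2-yl prop-2-ynoate
Product: 23 (5R,6S,7S,20S)-6,7-epoxy-5-hydroxy-20-{[(4R,6R)-2,2,6-trimethyl-1,3-dioxan-4-yl]methyl}-1-oxacycloicos-3-yn-2-one, via C3-methylzinc acetylide of the propiolate ester 22 (not isolated)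
Conditions: (R,R)-ProPhenol (0.4 equiv), Me2Zn (3 equiv), Ph3PO (0.8 equiv), toluene; slow addition of 21 to 2 mM, 4 °C; aq. NH4Cl
Reagents that add atoms: none
Why: Proposed new method: Me2Zn, activated by the dinuclear zinc–ProPhenol alkoxide, deprotonates the acidic propiolate C–H of 21 to the methylzinc acetylide 22; its alkynyl group sits on one zinc of the chiral complex while the formyl oxygen binds the other, so C3 is transferred to C4 within one complex. The closest known reaction types are the intermolecular zinc–ProPhenol addition of alkyl propiolates to aldehydes and the Nozaki–Hiyama–Kishi ring closure of iodoalkynes onto aldehydes; what is new is the use of the zinc-catalysed propiolate addition as a macrocyclisation. The 20-membered ring closes in a 20-exo-trig mode by attack of C3 on the exocyclic C4=O, and the flexible (CH2)12 tether should add no strain. The new stereocentre C4 (R) requires attack on the Re face of the formyl group (priorities O > C5 > H); the ligand sets this, and it is also the Cram-chelate sense, because zinc bridging the formyl and epoxide oxygens exposes the face flanked by H5 and leads to the threo epoxy alcohol. Ring closure must beat oligomerisation, which slow addition to about 2 mM should secure. Alkynyl must transfer in preference to methyl, which the low migratory aptitude of methyl on zinc should secure, and the mild Lewis acidity of zinc should leave the epoxide and acetonide intact. The zinc alkoxide formed at O4 cannot reach C1 through the linear alkyne, so the ester made in step 12 is safe.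

Step 14
Reactants: 23 (5R,6S,7S,20S)-6,7-epoxy-5-hydroxy-20-{[(4R,6R)-2,2,6-trimethyl-1,3-dioxan-4-yl]methyl}-1-oxacycloicos-3-yn-2-one
Product: 24 (5R,6S,7S,20S)-20-[(2R,4R)-2,4-dihydroxypentyl]-6,7-epoxy-5-hydroxy-1-oxacycloicos-3-yn-2-one
Conditions: PPTS (cat.), MeOH, rt
Reagents that add atoms: none
Why: Acid-catalysed transacetalisation to methanol. It is run at the alkyne stage because the linear C1–C2≡C3 unit prevents translactonisation by O4, and the trans-disubstituted epoxide flanked by an electron-poor carbinol should resist mild acid.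

Step 15
Reactants: 24 (5R,6S,7S,20S)-20-[(2R,4R)-2,4-dihydroxypentyl]-6,7-epoxy-5-hydroxy-1-oxacycloicos-3-yn-2-one
Product: 25 (3Z,5R,6S,7S,20S)-20-[(2R,4R)-2,4-dihydroxypentyl]-6,7-epoxy-5-hydroxy-1-oxacycloicos-3-en-2-one (target)
Conditions: H2 (1 atm), Pd/CaCO3 poisoned with Pb(OAc)2 (Lindlar catalyst), quinoline, EtOAc, 0 °C to rt
Reagents that add atoms: none
Why: Lindlar semi-hydrogenation; syn delivery of H2 on the catalyst surface gives the (Z)-enoate and quinoline should hold the reduction at the alkene. The conditions are neutral, so the 4-hydroxy-(2Z)-enoate is formed without acid or base and no stereocentre is touched.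

## Compound list

1 | hexadeca-1,15-diene | C=CCCCCCCCCCCCCC=C | starting material
2 | rac-2-(tetradec-13-en-1-yl)oxirane | C=CCCCCCCCCCCCCC1CO1 | intermediate
3 | (S)-2-(tetradec-13-en-1-yl)oxirane | C=CCCCCCCCCCCCC[C@H]1CO1 | intermediate
4 | 2-(tert-butyldimethylsilyl)-1,3-dithiane | CC(C)(C)[Si](C)(C)C1SCCCS1 | starting material
5 | (R)-2-methyloxirane | C[C@@H]1CO1 | starting material
6 | 2-lithio-2-(tert-butyldimethylsilyl)-1,3-dithiane | [Li]C1([Si](C)(C)C(C)(C)C)SCCCS1 | intermediate
7 | lithium (2S)-1-[2-(tert-butyldimethylsilyl)-1,3-dithian-2-yl]hexadec-15-en-2-olate | [Li+].[O-][C@H](CC1([Si](C)(C)C(C)(C)C)SCCCS1)CCCCCCCCCCCCC=C | intermediate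
8 | 2-lithio-2-[(2S)-2-(tert-butyldimethylsilyloxy)hexadec-15-en-1-yl]-1,3-dithiane | [Li]C1(C[C@@H](O[Si](C)(C)C(C)(C)C)CCCCCCCCCCCCC=C)SCCCS1 | intermediate
9 | (2R)-1-{2-[(2S)-2-(tert-butyldimethylsilyloxy)hexadec-15-en-1-yl]-1,3-dithian-2-yl}propan-2-ol | C[C@@H](O)CC1(C[C@@H](O[Si](C)(C)C(C)(C)C)CCCCCCCCCCCCC=C)SCCCS1 | intermediate
10 | (2R,6S)-6-(tert-butyldimethylsilyloxy)-2-hydroxyicos-19-en-4-one | C[C@@H](O)CC(=O)C[C@@H](O[Si](C)(C)C(C)(C)C)CCCCCCCCCCCCC=C | intermediate
11 | (2R,6S)-6-(tert-butyldimethylsilyloxy)-2-(diethylboryloxy)icos-19-en-4-one | CCB(CC)O[C@H](C)CC(=O)C[C@@H](O[Si](C)(C)C(C)(C)C)CCCCCCCCCCCCC=C | intermediate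
12 | (2R,4R,6S)-6-(tert-butyldimethylsilyloxy)icos-19-ene-2,4-diol | C[C@@H](O)C[C@@H](O)C[C@@H](O[Si](C)(C)C(C)(C)C)CCCCCCCCCCCCC=C | intermediate
13 | tert-butyldimethyl{[(2S)-1-[(4R,6R)-2,2,6-trimethyl-1,3-dioxan-4-yl]hexadec-15-en-2-yl]oxy}silane | C[C@@H]1C[C@H](C[C@@H](O[Si](C)(C)C(C)(C)C)CCCCCCCCCCCCC=C)OC(C)(C)O1 | intermediate
14 | (E)-but-2-enal | C/C=C/C=O | starting material
15 | (2E,16S)-16-(tert-butyldimethylsilyloxy)-17-[(4R,6R)-2,2,6-trimethyl-1,3-dioxan-4-yl]heptadec-2-enal | C[C@@H]1C[C@H](C[C@@H](O[Si](C)(C)C(C)(C)C)CCCCCCCCCCCC/C=C/C=O)OC(C)(C)O1 | intermediate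
16 | (2E,16S)-16-(tert-butyldimethylsilyloxy)-17-[(4R,6R)-2,2,6-trimethyl-1,3-dioxan-4-yl]heptadec-2-en-1-ol | C[C@@H]1C[C@H](C[C@@H](O[Si](C)(C)C(C)(C)C)CCCCCCCCCCCC/C=C/CO)OC(C)(C)O1 | intermediate
17 | [(2S,3S)-3-{(13S)-13-(tert-butyldimethylsilyloxy)-14-[(4R,6R)-2,2,6-trimethyl-1,3-dioxan-4-yl]tetradecyl}oxiran-2-yl]methanol | C[C@@H]1C[C@H](C[C@@H](O[Si](C)(C)C(C)(C)C)CCCCCCCCCCCC[C@@H]2O[C@H]2CO)OC(C)(C)O1 | intermediate
18 | (2S)-14-[(2S,3S)-3-(hydroxymethyl)oxiran-2-yl]-1-[(4S,6R)-2,2,6-trimethyl-1,3-dioxan-4-yl]tetradecan-2-ol | C[C@@H]1C[C@H](C[C@@H](O)CCCCCCCCCCCC[C@@H]2O[C@H]2CO)OC(C)(C)O1 | intermediate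
19 | (2R,3S)-3-{(13S)-13-hydroxy-14-[(4S,6R)-2,2,6-trimethyl-1,3-dioxan-4-yl]tetradecyl}oxirane-2-carbaldehyde | C[C@@H]1C[C@H](C[C@@H](O)CCCCCCCCCCCC[C@@H]2O[C@H]2C=O)OC(C)(C)O1 | intermediate
20 | prop-2-ynoic acid | C#CC(=O)O | starting material
21 | (2S)-14-[(2S,3R)-3-formyloxiran-2-yl]-1-[(4R,6R)-2,2,6-trimethyl-1,3-dioxan-4-yl]tetradecan-2-yl prop-2-ynoate | C[C@@H]1C[C@H](C[C@@H](OC(=O)C#C)CCCCCCCCCCCC[C@@H]2O[C@H]2C=O)OC(C)(C)O1 | intermediate
22 | C3-methylzinc acetylide of 21 | C[C@@H]1C[C@H](C[C@@H](OC(=O)C#C[Zn]C)CCCCCCCCCCCC[C@@H]2O[C@H]2C=O)OC(C)(C)O1 | intermediate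
23 | (5R,6S,7S,20S)-6,7-epoxy-5-hydroxy-20-{[(4R,6R)-2,2,6-trimethyl-1,3-dioxan-4-yl]methyl}-1-oxacycloicos-3-yn-2-one | C[C@@H]1C[C@H](C[C@@H]2CCCCCCCCCCCC[C@@H]3O[C@H]3[C@H](O)C#CC(=O)O2)OC(C)(C)O1 | intermediate
24 | (5R,6S,7S,20S)-20-[(2R,4R)-2,4-dihydroxypentyl]-6,7-epoxy-5-hydroxy-1-oxacycloicos-3-yn-2-one | C[C@@H](O)C[C@@H](O)C[C@@H]1CCCCCCCCCCCC[C@@H]2O[C@H]2[C@H](O)C#CC(=O)O1 | intermediate
25 | (3Z,5R,6S,7S,20S)-20-[(2R,4R)-2,4-dihydroxypentyl]-6,7-epoxy-5-hydroxy-1-oxacycloicos-3-en-2-one | C[C@@H](O)C[C@@H](O)C[C@@H]1CCCCCCCCCCCC[C@@H]2O[C@H]2[C@H](O)/C=C\C(=O)O1 | target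

## Step count and least certain steps

Total step count: 15. Longest linear sequence: 15 steps (from 1).

Step 13 (key step, proposed new method). The likely failure is intermolecular addition and oligomerisation winning over ring closure, because metalation of the alkyne is slow and one catalyst unit must hold both ends of the same molecule. A second failure is erosion of facial control if an unligated, Felkin-type background addition competes. The fallback uses known chemistry and runs from 19 to 23. Intermolecular zinc–ProPhenol addition of methyl propiolate to 19 should give the methyl 4-hydroxy-2-ynoate F1, with C4 set as in step 13. LiOH in aqueous THF at 0 °C then gives the dihydroxy ynoic seco acid F2. Shiina macrolactonisation (2-methyl-6-nitrobenzoic anhydride, DMAP, high dilution) closes O19–C1 to give 23; O4 cannot reach C1 through the linear alkyne, so only O19 can lactonise.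

Step 12. The likely failure is degradation of the unprotected 2,3-epoxy aldehyde (hydration, aldol-type oligomerisation) during the carbodiimide coupling, together with amine-initiated polymerisation of the propiolate. The fallback runs from 18 to 21 and makes the aldehyde only after the acylation. Selective silylation of the primary hydroxyl of 18 (Et3SiCl, imidazole, −40 °C) gives the primary triethylsilyl ether F3. Steglich esterification with 20 gives the silylated propiolate F4. HF·pyridine removes the silyl group to give the epoxy alcohol propiolate F5, and TEMPO/PhI(OAc)2 oxidation of F5 gives 21.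

Step 3. The likely failure is loss of the three-component order: Brook rearrangement before 5 is added (double alkylation by 3) or incomplete rearrangement (arrest at the mono-adduct). The fallback runs from 3 to 9 as a stepwise Corey–Seebach sequence without silyl relay. 2-Lithio-1,3-dithiane opens 3 to the dithianyl alcohol F6. t-BuMe2SiCl and imidazole give the silyl ether F7. Lithiation of F7 (t-BuLi, THF–HMPA, −78 °C) and opening of 5 give 9.

Step 15. The likely failure is over-reduction of the enoate, or retention and translactonisation of the polar tetraol on the basic catalyst support. The fallback runs from 23 to 25 and changes the order of the endgame. Semi-hydrogenation of the acetonide 23 under the same catalyst gives the less polar (Z)-enoate acetonide F8, which can be purified by chromatography. The acetonide is then cleaved with PPTS in MeOH at 0 °C to give 25.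

## Further compounds

F1 | step 13 | methyl (4R)-4-hydroxy-4-[(2S,3S)-3-{(13S)-13-hydroxy-14-[(4S,6R)-2,2,6-trimethyl-1,3-dioxan-4-yl]tetradecyl}oxiran-2-yl]but-2-ynoate | C[C@@H]1C[C@H](C[C@@H](O)CCCCCCCCCCCC[C@@H]2O[C@H]2[C@H](O)C#CC(=O)OC)OC(C)(C)O1
F2 | step 13 | (4R)-4-hydroxy-4-[(2S,3S)-3-{(13S)-13-hydroxy-14-[(4S,6R)-2,2,6-trimethyl-1,3-dioxan-4-yl]tetradecyl}oxiran-2-yl]but-2-ynoic acid | C[C@@H]1C[C@H](C[C@@H](O)CCCCCCCCCCCC[C@@H]2O[C@H]2[C@H](O)C#CC(=O)O)OC(C)(C)O1
F3 | step 12 | (2S)-1-[(4S,6R)-2,2,6-trimethyl-1,3-dioxan-4-yl]-14-[(2S,3S)-3-{[(triethylsilyl)oxy]methyl}oxiran-2-yl]tetradecan-2-ol | C[C@@H]1C[C@H](C[C@@H](O)CCCCCCCCCCCC[C@@H]2O[C@H]2CO[Si](CC)(CC)CC)OC(C)(C)O1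
F4 | step 12 | (2S)-1-[(4R,6R)-2,2,6-trimethyl-1,3-dioxan-4-yl]-14-[(2S,3S)-3-{[(triethylsilyl)oxy]methyl}oxiran-2-yl]tetradecan-2-yl prop-2-ynoate | C[C@@H]1C[C@H](C[C@@H](OC(=O)C#C)CCCCCCCCCCCC[C@@H]2O[C@H]2CO[Si](CC)(CC)CC)OC(C)(C)O1
F5 | step 12 | (2S)-14-[(2S,3S)-3-(hydroxymethyl)oxiran-2-yl]-1-[(4R,6R)-2,2,6-trimethyl-1,3-dioxan-4-yl]tetradecan-2-yl prop-2-ynoate | C[C@@H]1C[C@H](C[C@@H](OC(=O)C#C)CCCCCCCCCCCC[C@@H]2O[C@H]2CO)OC(C)(C)O1
F6 | step 3 | (2S)-1-(1,3-dithian-2-yl)hexadec-15-en-2-ol | S1CCCSC1C[C@@H](O)CCCCCCCCCCCCC=C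
F7 | step 3 | tert-butyl{[(2S)-1-(1,3-dithian-2-yl)hexadec-15-en-2-yl]oxy}dimethylsilane | S1CCCSC1C[C@@H](O[Si](C)(C)C(C)(C)C)CCCCCCCCCCCCC=C
F8 | step 15 | (3Z,5R,6S,7S,20S)-6,7-epoxy-5-hydroxy-20-{[(4R,6R)-2,2,6-trimethyl-1,3-dioxan-4-yl]methyl}-1-oxacycloicos-3-en-2-one | C[C@@H]1C[C@H](C[C@@H]2CCCCCCCCCCCC[C@@H]3O[C@H]3[C@H](O)/C=C\C(=O)O2)OC(C)(C)O1
A1 | alternative 1 | (2Z)-seco acid with O4 tert-butyldimethylsilyl ether, 5,6-epoxide, free O19–H and 21,23-acetonide, all centres arranged as in 25 | C[C@@H]1C[C@H](C[C@@H](O)CCCCCCCCCCCC[C@@H]2O[C@H]2[C@H](O[Si](C)(C)C(C)(C)C)/C=C\C(=O)O)OC(C)(C)O1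
A2 | alternative 1 | O4 tert-butyldimethylsilyl ether of the 21,23-acetonide of 25 | C[C@@H]1C[C@H](C[C@@H]2CCCCCCCCCCCC[C@@H]3O[C@H]3[C@H](O[Si](C)(C)C(C)(C)C)/C=C\C(=O)O2)OC(C)(C)O1
A3 | alternative 2 | (Z)-2-iodoalkene (C2=C3) with O4 triethylsilyl ether, 5,6-epoxide, free O19–H and 21,23-acetonide, all centres arranged as in 25 | C[C@@H]1C[C@H](C[C@@H](O)CCCCCCCCCCCC[C@@H]2O[C@H]2[C@H](O[Si](CC)(CC)CC)/C=C\I)OC(C)(C)O1
A4 | alternative 2 | O4 triethylsilyl ether of the 21,23-acetonide of 25 | C[C@@H]1C[C@H](C[C@@H]2CCCCCCCCCCCC[C@@H]3O[C@H]3[C@H](O[Si](CC)(CC)CC)/C=C\C(=O)O2)OC(C)(C)O1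
A5 | alternative 3 | (2S)-1-[(4R,6R)-2,2,6-trimethyl-1,3-dioxan-4-yl]hexadec-15-en-2-yl 4-hydroxyhex-5-en-2-ynoate, C4 arranged as in 25 | C[C@@H]1C[C@H](C[C@@H](OC(=O)C#C[C@@H](O)C=C)CCCCCCCCCCCCC=C)OC(C)(C)O1
A6 | alternative 3 | 20-membered 2-ynoate lactone with (5E)-alkene and C4 hydroxyl, 21,23-acetonide, centres arranged as in 25 | C[C@@H]1C[C@H](C[C@@H]2CCCCCCCCCCCC/C=C/[C@H](O)C#CC(=O)O2)OC(C)(C)O1
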